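Left-handed product forms at 764 /M²/s times coupling partner, free catalyst and left-handed substrate multiplied together, so each order asks how those three stand at the moment of 5.0% conversion.

left-handed substrate 0.085 M; coupling partner 1.10 equiv; free catalyst 0.18 mol%; right-handed substrate 0.085 M

    coupling partner + free catalyst + left-handed substrate → free catalyst + left-handed product (k1 = 764 /M²/s)
    coupling partner + free catalyst + right-handed substrate → free catalyst + right-handed product (k2 = 11.0 /M²/s)
    2 coupling partner → self-condensation product (k3 = 0.00856 /M/s)
    free catalyst → spent catalyst (k4 = 0.00143 /s)

- apparent order in free catalyst when 5.0% of the left-handed substrate and right-handed substrate together are converted (percent change of the rate of making left-handed product for one percent more free catalyst charged)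
- apparent order in coupling partner when 5.0% of the left-handed substrate and right-handed substrate together are converted (percent change of the rate of making left-handed product for one percent more coupling partner charged)

- free catalyst is single-handed; left-handed substrate and right-handed substrate are mirror images of each other, charged as a racemate, each of them at the stated concentration
- two of one species on the left: rate k times its square, two consumed each time
- charge of left-handed substrate (flask): 0.085 M

This reckoning takes the equivalents and the loading on the left-handed charge, so coupling partner starts at 0.0935 M and free catalyst at 1.53 × 10⁻⁴ M. The conversion needs 0.00850 M of substrate, nearly all of it left-handed by the turnover rates. The mean-rate clock is that amount divided by the mean of the starting and final rates: 0.168 min.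

The ladder starts with this clock. Left-handed substrate has a half-life of 1.06 min at the charge, free catalyst 8.08 min, coupling partner by self-condensation 10.4 min, and right-handed substrate 73.4 min, each longer than the one before . By the clock, free catalyst has lost 1.44%, and self-condensation has taken 0.00137 M of coupling partner, leaving 0.0836 M.

Both substrates fall along one ratio of constants, so left-handed substrate at that conversion stays put when the charge of free catalyst or coupling partner changes. More catalyst shortens the clock, and both losses shrink with it, so the order in free catalyst is one plus the two lost fractions: 1.03. With more coupling partner the draw of the conversion stays the same, self-condensation grows in step with the charge, and the shorter clock saves free catalyst, which gives 1.12.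

The forecast gave 1.03 and 1.116, with left-handed substrate at that conversion “fixed whatever the charges”.

The simulation gives 1.0 and 1.1. At 0.169 min, spent catalyst stands at 1.44% of the catalyst, where the clock gave 1.44%. A second flask with twice the free catalyst has its clock at half, and the reckoned order predicts a rate factor of 2.04; that flask reads 2.03. In the first flask at 1.18 min, the half-life of coupling partner by the left-handed route is 2.2 min, shorter than the 90 min by the right-handed route. In that flask at 25.0 min, 17% of the left-handed substrate charged remains, against 97% of the right-handed.

(The rate constants are invented; what happens was integrated by code.)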